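1. 2.86 is the number to start from: the beta run's 20 % of target over the epsilon run's 7 %, both read at 50.0 min and both at 0.40 M of starting material, each with a scatter of 1.5 percentage points.

| setting | epsilon | beta | zeta | flask |
|---|---|---|---|---|
| starting material | 0.40 M | 0.40 M | 0.60 M | 0.40 M |
| reagent in the second phase | 0.55 equiv | 2.2 equiv | 1.1 equiv | 1.10 equiv |
| remark | run made earlier | run made earlier | run made earlier |  |
| time |  |  |  | 40 min |
| volume of the second phase over the first |  |  |  | 0.50 |

| run | time / min | target / % | starting material / % |
|---|---|---|---|
| epsilon | 4.00 | 1 | 99 |
| epsilon | 6.00 | 3 | 99 |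
| epsilon | 8.00 | 0 | 100 |
| epsilon | 15.0 | 2 | 99 |
| epsilon | 20.0 | 1 | 98 |
| epsilon | 30.0 | 2 | 96 |
| epsilon | 50.0 | 7 | 94 |
| beta | 4.00 | 0 | 99 |
| beta | 6.00 | 1 | 101 |
| beta | 8.00 | 1 | 99 |
| beta | 15.0 | 5 | 98 |
| beta | 20.0 | 9 | 93 |
| beta | 30.0 | 14 | 87 |
| beta | 50.0 | 20 | 77 |
| zeta | 4.00 | 2 | 99 |
| zeta | 8.00 | 2 | 97 |
| zeta | 15.0 | 3 | 95 |
| zeta | 25.0 | 7 | 88 |
| zeta | 50.0 | 12 | 87 |

(readings scatter by 1.5 percentage points)

- in the second phase: reagent in the second phase; everything else is in the first
- charges count per volume of the first phase; a concentration in a rate is the amount of a species over the volume of its own phase; every rate counts per litre of the first phase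
- the earlier runs hold the two phases in the same ratio of volumes as the flask asked about

1. amount of target at 40 min, in percent of the starting material charged
2. the change that raises the amount of target at 40 min, in percent of the starting material charged most ("none" if none brings more than 2 percentage points) (dusk / midnight / none)
3. amount of target at 40 min, in percent of the starting material charged, after dusk

2. The reagent charges of those two runs stand in the ratio 4.00, so target rose less than in proportion.

3. Call n the apparent reaction order in reagent, the logarithm of the target ratio over the logarithm of the charge ratio: 0.757. Its weak point is the small epsilon reading.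

4. The flask's 1.10 equiv lies between the two charges, so n puts it at 11.8 % at 50.0 min.

5. The midpoint of the beta readings at 30.0 min and 50.0 min gives a factor 0.850 for going back to 40 min, so this reckoning gives 10.1 %.

6. The forecast says 8 %, midnight and 10.5 %, holding that “percent target scales about linearly with reagent concentration”; the reckoning above lies higher.

    reagent in the reaction phase ⇌ reagent in the second phase, rate k1*([reagent in the reaction phase] - [reagent in the second phase]/K1) per volume of the first phase (partition coefficient = 3.12, kL = 0.0177 /min)
    starting material + reagent in the reaction phase ⇌ target (K = 2.06 /M, k = 0.0829 /M/min)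
    reagent in the reaction phase + target → over-reacted product (k = 0.0474 /M/min)

The flask gives 9.49 % of target, with midnight the best change and 13.2 % after dusk. At 40.0 min the second phase of this flask still holds 71.0 % of its reagent. Now use n on the midnight flask: it puts doubling the charge at a factor 1.69 on 9.49 %, an estimated gain of 6.5 points against the 7.5 points the midnight flask shows. In this flask dusk multiplies the target by 1.39, which equals doubling at an order of 0.481, so dusk would lead if a run doubling this flask's charge showed n below that value, and the n read here, 0.757, stands above it.

The runs stem from a simulated flask for an exercise; noise was put on by code.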